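**Retrosynthetic overview**
- Target ⇐ Baeyer–Villiger oxidation (C1 acetyl → C1 acetoxy, retention) of a cis-fused octalin methyl ketone.
- Octalin ⇐ intramolecular Diels–Alder reaction of a (Z)-enone / (E,E)-dienyl acetate triene (bonds C2–C7 and C1–C10); C1, C2, C7 and C10 are set under control of C3/C4.
- Triene ⇐ pyranyl methyl ketal that masks the (Z)-enone and the C4 hydroxyl in one ring; C5–C6 bond by acylation of an alkenyllithium, C7–C10 diene by allylic oxidation and dienol acetylation.
- Pyranyl ester ⇐ organocatalytic asymmetric hetero-Diels–Alder reaction of a silyl dienol ether with ethyl glyoxylate (sets C3 and C4, locks the Z olefin).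
- Ring order: temporary dihydropyran first; after its opening, carbocyclic rings A and B close together.

Assumption: 1, 3, 6 and 7 are taken as commercial. Locants C1–C10 follow the ring atoms of the target SMILES: C1 and C10 carry OAc, C2 and C7 are the ring-fusion carbons, C3 carries Me, C4 carries OH, C5 is the ketone, C6 carries the isopropylidene, C8=C9 is the ring olefin.

**Step 1**
Reactants: 1 (E)-hex-3-en-2-one
Product: 2 (2Z,4E)-2-[(tert-butyldimethylsilyl)oxy]hexa-2,4-diene
Conditions: TBSOTf, Et3N, CH2Cl2, 0 °C to rt (equilibrating), distillation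
Reagents that add atoms: tert-butyldimethylsilyl trifluoromethanesulfonate, CC(C)(C)[Si](C)(C)OS(=O)(=O)C(F)(F)F
Why: Soft enolisation (silyl triflate/amine) under equilibrating conditions removes a γ-hydrogen and gives the more substituted, fully conjugated linear silyl dienol ether, the Z enol-ether geometry being the one free of allylic strain; no stereocentre is formed.

**Step 2**
Reactants: 2 (2Z,4E)-2-[(tert-butyldimethylsilyl)oxy]hexa-2,4-diene; 3 ethyl glyoxylate
Product: 5 ethyl (2S,3R)-6-methoxy-3,6-dimethyl-3,6-dihydro-2H-pyran-2-carboxylate, via silyl ketal 4 (not isolated)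
Conditions: chiral BINOL-derived imidodiphosphorimidate Brønsted acid (IDPi, 2 mol%, enantiomer chosen for 2S,3R), toluene, –60 °C; then MeOH, PPTS, 0 °C
Reagents that add atoms: methanol, CO
Why: Proposed new method: the IDPi acid is silylated by 2 and the silylium/chiral-anion pair activates the aldehyde oxygen of 3, the s-cis diene (small OSi group inside) attacks through its methyl-bearing terminus in a concerted asynchronous endo [4+2] array so that C–C bond formation is followed at once by O–C closure onto the incipient silyloxocarbenium carbon, which locks the future enone in its Z form and places the ester cis to the C3 methyl (2S,3R) while the confined chiral anion selects the aldehyde face, and acidic methanol then exchanges the labile anomeric silyl ether for OMe (C6 epimers, inconsequential); the closest known reaction types are the disulfonimide- and IDPi-catalysed hetero-Diels–Alder reactions of aldehydes with siloxy dienes and the vinylogous Mukaiyama aldol reaction, neither shown for a 1-alkyl-1-siloxy diene that keeps its ketal oxygen.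

**Step 3**
Reactants: 6 1,1-dibromo-2-methylprop-1-ene; 7 1-bromo-3-methylbut-2-ene (prenyl bromide)
Product: 9 3-bromo-2,6-dimethylhepta-2,5-diene, via lithium carbenoid 8 (not isolated)
Conditions: n-BuLi, THF–Et2O, –105 °C; then 7, –105 to –60 °C
Reagents that add atoms: none
Why: Bromine–lithium exchange on the gem-dibromoalkene gives the α-bromoalkenyllithium, which is alkylated by the allylic bromide (carbenoid alkylation, SN2) below its rearrangement temperature; the two olefin substituents are identical, so no geometry or stereocentre is at stake.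

**Step 4**
Reactants: 9 3-bromo-2,6-dimethylhepta-2,5-diene; 5 ethyl (2S,3R)-6-methoxy-3,6-dimethyl-3,6-dihydro-2H-pyran-2-carboxylate
Product: 11 1-[(2S,3R)-6-methoxy-3,6-dimethyl-3,6-dihydro-2H-pyran-2-yl]-5-methyl-2-(propan-2-ylidene)hex-4-en-1-one, via alkenyllithium 10 (not isolated)
Conditions: t-BuLi (2.0 equiv), Et2O, –78 °C; then 5, THF, –78 °C; NH4Cl (aq) at –78 °C
Reagents that add atoms: none
Why: Halogen–lithium exchange followed by acyl substitution, in which the hindered tetrasubstituted alkenyllithium adds once to the α-alkoxy ester and the chelated tetrahedral lithium hemiketal collapses to the cross-conjugated ketone only on quench; the ketal is inert to the organolithium and C3/C4 are untouched.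

**Step 5**
Reactants: 11 1-[(2S,3R)-6-methoxy-3,6-dimethyl-3,6-dihydro-2H-pyran-2-yl]-5-methyl-2-(propan-2-ylidene)hex-4-en-1-one
Product: 12 (2E)-6-[(2S,3R)-6-methoxy-3,6-dimethyl-3,6-dihydro-2H-pyran-2-yl]-2-methyl-6-oxo-5-(propan-2-ylidene)hex-2-enal
Conditions: SeO2 (1.2 equiv), pyridine, 1,4-dioxane, 70 °C
Reagents that add atoms: selenium dioxide, O=[Se]=O
Why: Selenium dioxide allylic oxidation (ene reaction, then [2,3]-shift) attacks the electron-rich trisubstituted prenyl olefin at its (E)-methyl group and carries it to the (E)-enal, the enone-bound isopropylidene and the ring olefin being less electron-rich and pyridine buffering the acid-labile ketal.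

**Step 6**
Reactants: 12 (2E)-6-[(2S,3R)-6-methoxy-3,6-dimethyl-3,6-dihydro-2H-pyran-2-yl]-2-methyl-6-oxo-5-(propan-2-ylidene)hex-2-enal
Product: 13 (1E,3E)-6-[(2S,3R)-6-methoxy-3,6-dimethyl-3,6-dihydro-2H-pyran-2-yl]-2-methyl-6-oxo-5-(propan-2-ylidene)hexa-1,3-dien-1-yl acetate
Conditions: Ac2O, Et3N, DMAP (cat.), CH2Cl2, 0 °C to rt
Reagents that add atoms: acetic anhydride, CC(=O)OC(C)=O
Why: Dienol acetate formation, in which the doubly allylic γ-hydrogens (C7) of the enal are removed and the dienolate is O-acetylated to the (1E,3E)-1-acetoxydiene (acetoxy anti to the vinyl group); the hydroxyl is still tied up in the ketal so only C10 is acetylated, and the hindered C4–H is not touched by the mild base.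

**Step 7**
Reactants: 13 (1E,3E)-6-[(2S,3R)-6-methoxy-3,6-dimethyl-3,6-dihydro-2H-pyran-2-yl]-2-methyl-6-oxo-5-(propan-2-ylidene)hexa-1,3-dien-1-yl acetate
Product: 16 (3S,4R,4aS,5R,6R,8aS)-5-acetyl-3-hydroxy-4,7-dimethyl-2-oxo-1-(propan-2-ylidene)-1,2,3,4,4a,5,6,8a-octahydronaphthalen-6-yl acetate, via hemiketal 14 (not isolated), via open-chain hydroxy enone 15 (not isolated)
Conditions: AcOH–THF–H2O, rt; concentrate; then toluene, BHT, 90 °C
Reagents that add atoms: water, O
Why: Mild hydrolysis frees the hemiketal, whose ring-opened (Z)-δ-hydroxy enone undergoes an intramolecular Diels–Alder reaction through the endo transition state (acetyl and tether under the (E,E)-diene), which gives the cis ring fusion with H1, H2, H7 and H10 all cis, while a chair-like tether with the C3 methyl and C4 hydroxyl equatorial and the diene axial (no allylic strain with the isopropylidene) selects the diene face.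

**Step 8**
Reactants: 16 (3S,4R,4aS,5R,6R,8aS)-5-acetyl-3-hydroxy-4,7-dimethyl-2-oxo-1-(propan-2-ylidene)-1,2,3,4,4a,5,6,8a-octahydronaphthalen-6-yl acetate
Product: 17 (3S,4R,4aS,5R,6S,8aR)-3-hydroxy-4,7-dimethyl-2-oxo-1-(propan-2-ylidene)-1,2,3,4,4a,5,6,8a-octahydronaphthalene-5,6-diyl diacetate (CNP0333818.1)
Conditions: (Me3SiO)2 (2 equiv), Me3SiOTf (10 mol%), CH2Cl2, –40 °C; NaHCO3 (aq)
Reagents that add atoms: bis(trimethylsilyl) peroxide, C[Si](C)(C)OO[Si](C)(C)C
Why: Baeyer–Villiger oxidation in which the secondary C1 carbon migrates in preference to methyl with retention of configuration; this silyl peroxide reagent does not epoxidise C=C bonds, the hindered conjugated C5 ketone does not react, and the transiently silylated C4 hydroxyl is freed on work-up.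

**Compound list**
1 | (E)-hex-3-en-2-one | CC(=O)/C=C/CC | starting material
2 | (2Z,4E)-2-[(tert-butyldimethylsilyl)oxy]hexa-2,4-diene | C/C=C/C=C(\O[Si](C)(C)C(C)(C)C)C | intermediate
3 | ethyl glyoxylate (ethyl 2-oxoacetate) | O=CC(=O)OCC | starting material
4 | ethyl (2S,3R)-6-[(tert-butyldimethylsilyl)oxy]-3,6-dimethyl-3,6-dihydro-2H-pyran-2-carboxylate (C6 not defined) | CC1(O[Si](C)(C)C(C)(C)C)C=C[C@@H](C)[C@H](O1)C(=O)OCC | intermediate
5 | ethyl (2S,3R)-6-methoxy-3,6-dimethyl-3,6-dihydro-2H-pyran-2-carboxylate (C6 epimers) | CC1(OC)C=C[C@@H](C)[C@H](O1)C(=O)OCC | intermediate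
6 | 1,1-dibromo-2-methylprop-1-ene | CC(C)=C(Br)Br | starting material
7 | 1-bromo-3-methylbut-2-ene (prenyl bromide) | CC(C)=CCBr | starting material
8 | (1-bromo-2-methylprop-1-en-1-yl)lithium | CC(C)=C([Li])Br | intermediate
9 | 3-bromo-2,6-dimethylhepta-2,5-diene | CC(C)=C(Br)CC=C(C)C | intermediate
10 | (2,6-dimethylhepta-2,5-dien-3-yl)lithium | CC(C)=C([Li])CC=C(C)C | intermediate
11 | 1-[(2S,3R)-6-methoxy-3,6-dimethyl-3,6-dihydro-2H-pyran-2-yl]-5-methyl-2-(propan-2-ylidene)hex-4-en-1-one | CC1(OC)C=C[C@@H](C)[C@H](O1)C(=O)C(=C(C)C)CC=C(C)C | intermediate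
12 | (2E)-6-[(2S,3R)-6-methoxy-3,6-dimethyl-3,6-dihydro-2H-pyran-2-yl]-2-methyl-6-oxo-5-(propan-2-ylidene)hex-2-enal | CC1(OC)C=C[C@@H](C)[C@H](O1)C(=O)C(=C(C)C)C/C=C(C)/C=O | intermediate
13 | (1E,3E)-6-[(2S,3R)-6-methoxy-3,6-dimethyl-3,6-dihydro-2H-pyran-2-yl]-2-methyl-6-oxo-5-(propan-2-ylidene)hexa-1,3-dien-1-yl acetate | CC1(OC)C=C[C@@H](C)[C@H](O1)C(=O)C(=C(C)C)/C=C/C(C)=C/OC(C)=O | intermediate
14 | (1E,3E)-6-[(2S,3R)-6-hydroxy-3,6-dimethyl-3,6-dihydro-2H-pyran-2-yl]-2-methyl-6-oxo-5-(propan-2-ylidene)hexa-1,3-dien-1-yl acetate | CC1(O)C=C[C@@H](C)[C@H](O1)C(=O)C(=C(C)C)/C=C/C(C)=C/OC(C)=O | intermediate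
15 | (1E,3E,7S,8R,9Z)-7-hydroxy-2,8-dimethyl-6,11-dioxo-5-(propan-2-ylidene)dodeca-1,3,9-trien-1-yl acetate | CC(=O)/C=C\[C@@H](C)[C@H](O)C(=O)C(=C(C)C)/C=C/C(C)=C/OC(C)=O | intermediate
16 | (3S,4R,4aS,5R,6R,8aS)-5-acetyl-3-hydroxy-4,7-dimethyl-2-oxo-1-(propan-2-ylidene)-1,2,3,4,4a,5,6,8a-octahydronaphthalen-6-yl acetate | CC(=O)[C@@H]1[C@@H]2[C@@H](C)[C@H](O)C(=O)C(=C(C)C)[C@@H]2C=C(C)[C@@H]1OC(C)=O | intermediate
17 | (3S,4R,4aS,5R,6S,8aR)-3-hydroxy-4,7-dimethyl-2-oxo-1-(propan-2-ylidene)-1,2,3,4,4a,5,6,8a-octahydronaphthalene-5,6-diyl diacetate | CC(=O)O[C@@H]1[C@@H]2[C@@H](C)[C@H](O)C(=O)C(=C(C)C)[C@@H]2C=C(C)[C@@H]1OC(C)=O | target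

**Step count**
Total steps: 8. Longest linear sequence: 7 (steps 1, 2, 4, 5, 6, 7, 8; step 3 runs in parallel).

**Steps most likely to fail, with fallbacks**

Step 2 (the proposed new hetero-Diels–Alder reaction). The diene may react through an open s-trans (Mukaiyama aldol) pathway and give the (E)-enone, or with low enantioselectivity. The fallback uses known chemistry, sets out from 3 and comes back at 5. Propanal and 3 are joined in a syn-selective enamine cross-aldol reaction (axially chiral binaphthyl amino sulfonamide as secondary-amine catalyst, NMP, 0 °C) to give ethyl (2S,3S)-2-hydroxy-3-methyl-4-oxobutanoate F1. The crude aldehyde is olefinated Z-selectively with the potassium salt of bis(2,2,2-trifluoroethyl) (2-oxopropyl)phosphonate (KN(SiMe3)2, 18-crown-6, THF, –78 °C; Still–Gennari-type Horner–Wadsworth–Emmons reaction). The (Z)-enone closes to ethyl (2S,3R)-6-hydroxy-3,6-dimethyl-3,6-dihydro-2H-pyran-2-carboxylate F2, and MeOH/PPTS converts this into 5.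

Step 4 (single acylation of a hindered alkenyllithium by an ester). Double addition, or deprotonation at C4 with loss of the cis relationship, may compete. The fallback sets out from 5 and comes back at 11 by a reduce/add/oxidise sequence. i-Bu2AlH (CH2Cl2, –78 °C) gives (2S,3R)-6-methoxy-3,6-dimethyl-3,6-dihydro-2H-pyran-2-carbaldehyde F3. Alkenyllithium 10 adds to it (THF, –78 °C; aldehyde addition outruns enolisation) to give 1-[(2S,3R)-6-methoxy-3,6-dimethyl-3,6-dihydro-2H-pyran-2-yl]-5-methyl-2-(propan-2-ylidene)hex-4-en-1-ol F4 as a carbinol mixture. Dess–Martin periodinane/NaHCO3 oxidises F4 to 11.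

Step 7 (thermal cycloaddition through the hemiketal equilibrium). The open form may be too scarce, the endo preference of the uncatalysed reaction may be modest, or the hemiketal may dehydrate on heating. The fallback sets out from 13 and comes back at 16, and replaces the thermal reaction by a Lewis-acid-catalysed cycloaddition of a protected open-chain trienone. After the same hydrolysis to 14/15, Et3SiOTf/2,6-lutidine (CH2Cl2, –78 °C) traps the open form as (1E,3E,7S,8R,9Z)-2,8-dimethyl-6,11-dioxo-5-(propan-2-ylidene)-7-[(triethylsilyl)oxy]dodeca-1,3,9-trien-1-yl acetate F5. Me2AlCl (CH2Cl2, –78 to –40 °C) coordinates the acetyl group and enforces the endo, cis-fused cycloaddition to (3S,4R,4aS,5R,6R,8aS)-5-acetyl-4,7-dimethyl-2-oxo-1-(propan-2-ylidene)-3-[(triethylsilyl)oxy]-1,2,3,4,4a,5,6,8a-octahydronaphthalen-6-yl acetate F6. HF·pyridine (THF, 0 °C) then gives 16.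

**Further compounds**
F1 | step 2 | ethyl (2S,3S)-2-hydroxy-3-methyl-4-oxobutanoate | O=C[C@@H](C)[C@H](O)C(=O)OCC
F2 | step 2 | ethyl (2S,3R)-6-hydroxy-3,6-dimethyl-3,6-dihydro-2H-pyran-2-carboxylate | CC1(O)C=C[C@@H](C)[C@H](O1)C(=O)OCC
F3 | step 4 | (2S,3R)-6-methoxy-3,6-dimethyl-3,6-dihydro-2H-pyran-2-carbaldehyde | CC1(OC)C=C[C@@H](C)[C@H](O1)C=O
F4 | step 4 | 1-[(2S,3R)-6-methoxy-3,6-dimethyl-3,6-dihydro-2H-pyran-2-yl]-5-methyl-2-(propan-2-ylidene)hex-4-en-1-ol | CC1(OC)C=C[C@@H](C)[C@H](O1)C(O)C(=C(C)C)CC=C(C)C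
F5 | step 7 | (1E,3E,7S,8R,9Z)-2,8-dimethyl-6,11-dioxo-5-(propan-2-ylidene)-7-[(triethylsilyl)oxy]dodeca-1,3,9-trien-1-yl acetate | CC(=O)/C=C\[C@@H](C)[C@H](O[Si](CC)(CC)CC)C(=O)C(=C(C)C)/C=C/C(C)=C/OC(C)=O
F6 | step 7 | (3S,4R,4aS,5R,6R,8aS)-5-acetyl-4,7-dimethyl-2-oxo-1-(propan-2-ylidene)-3-[(triethylsilyl)oxy]-1,2,3,4,4a,5,6,8a-octahydronaphthalen-6-yl acetate | CC(=O)[C@@H]1[C@@H]2[C@@H](C)[C@H](O[Si](CC)(CC)CC)C(=O)C(=C(C)C)[C@@H]2C=C(C)[C@@H]1OC(C)=O
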